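## Retrosynthetic overview

1. Late stage: the exo-methylene comes from a C3 carboxyl group, the butenoyl group from a C7 acetyl group, and the C8 ester from acylation. The cis γ-lactone (ring A) is closed by SN2 inversion at C8a with a malonate ester.
2. C5–OH and C6–CH3 come from an exocyclic methylene at C6 (allylic oxidation, then hydroxyl-directed hydrogenation). C7–OH comes from oxidation of a silyl enol ether.
3. The cycloheptane (ring B) comes from a cyclopentane: the C4–C7 bond of a 1-acetyl-7-methylidenebicyclo[3.2.0]heptane is cut by ketyl fragmentation, a two-carbon ring expansion driven by cyclobutane strain.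
4. Key disconnection: C4–C5 and C6–C7 by head-to-head [2+2] photocycloaddition of allene to a 1-acetylcyclopentene. The enabling feature is that C7, a quaternary carbinol carbon carrying an acyl group, is joined to the ring CH2 (C4) through exactly two carbons (C5, C6), one with a one-carbon branch. The acyl group is both the enone chromophore and the ketyl trigger, and the C6 methyl marks the central carbon of allene.
5. Order of ring formation: cyclopentene (bought) → cyclobutane (step 4) → cycloheptane (step 5) → lactone (step 13).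

Key step: step 4

Remark 1: locants C2–C8a are those of the cyclohepta[b]furan skeleton of the target (carbocycle C3a–C4–C5–C6–C7–C8–C8a, lactone α-carbon C3) and are used for all intermediates.
Remark 2: the (3aS,6aS)-enone 1 is assumed to be a purchasable building block.

## Route

Step 1
Reactants: 1 (3aS,6aS)-2,2-dimethyl-3a,6a-dihydro-4H-cyclopenta[d][1,3]dioxol-4-one; 2 di-tert-butyl malonate
Product: 3 malonate Michael adduct (ketone)
Conditions: KOtBu (10 mol %), THF, −20 → 0 °C
Reagents that add atoms: none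
Why: Michael addition of the soft malonate anion should occur on the convex face, anti to the cis-fused acetonide, which sets C3a trans to both ring oxygens.

Step 2
Reactants: 3 malonate Michael adduct
Product: 4 enol triflate
Conditions: LiN(SiMe3)2 (2.2 equiv), THF, −78 °C; PhNTf2, −78 → 0 °C
Reagents that add atoms: N-phenylbis(trifluoromethanesulfonimide), O=S(=O)(N(c1ccccc1)S(=O)(=O)C(F)(F)F)C(F)(F)F
Why: kinetic enolisation of the malonate/ketone dianion at the unhindered CH2 (not at the alkoxy-bearing methine) and O-sulfonylation of the more reactive ketone enolate should give the enol triflate (enol triflate formation); no stereocentre is formed.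

Step 3
Reactants: 4 enol triflate; 5 tributyl(1-ethoxyvinyl)stannane
Product: 7 1-acetylcyclopentene, via ethoxydiene 6 (not isolated)
Conditions: Pd(PPh3)4 (5 mol %), LiCl, THF, 65 °C; then 1 M HCl, THF, 0 °C
Reagents that add atoms: water, O
Why: Stille coupling of the enol triflate with the α-ethoxyvinylstannane (an acetyl anion equivalent) and mild hydrolysis of the enol ether should give the conjugated methyl ketone; the stereocentres are untouched.

Step 4
Reactants: 7 1-acetylcyclopentene; 8 propa-1,2-diene (allene)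
Product: 9 cis-fused methylidenecyclobutane photoadduct
Conditions: hν (medium-pressure Hg lamp, uranium-glass filter, λ > 340 nm), excess 8, CH2Cl2, −78 °C
Reagents that add atoms: none
Why: Irradiation into the n→π* band gives the triplet enone, which bonds first through the acetyl-bearing carbon C7 to the central allene carbon; the resulting triplet 1,4-biradical (alkyl radical at C4, allyl radical) undergoes spin inversion and closes at the allene terminus (C5) onto C4. The closest known reaction type is the head-to-head [2+2] photocycloaddition of allene to cyclic enones, which gives β,γ-unsaturated ketones with the methylidene carbon next to the carbonyl-bearing ring-fusion carbon. The four-membered ring closes by radical recombination across the former C4=C7 double bond (formal [2+2]), and the five-membered ring allows only the cis-fused bicyclo[3.2.0]heptane. The two new stereocentres (C4 and C7) are therefore cis to each other; the face of addition (expected anti to the acetonide) is immaterial, because C7 becomes sp2 and C4 becomes CH2 in step 5. The step needs only regioselectivity (central allene carbon to C7, terminal carbon to C4), secured by formation of the allyl radical from allene, and chemoselectivity against enone dimerisation and against a photochemical 1,3-acyl shift of the product, secured by excess allene, low temperature and the long-wavelength filter.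

Step 5
Reactants: 9 photoadduct
Product: 11 ring-expanded triethylsilyl dienol ether, via samarium dienolate 10 (not isolated)
Conditions: SmI2 (2.5 equiv), HMPA, t-BuOH (2 equiv), Et3SiCl (3 equiv), THF, −78 °C
Reagents that add atoms: chlorotriethylsilane, CC[Si](Cl)(CC)CC
Why: ketyl radical-anion fragmentation of the cyclobutyl ketone should cut only C4–C7 (cutting C6–C7 would give a vinyl radical), release the ring strain and expand the ring by two carbons; the C4 radical is reduced and protonated, the trivalent samarium dienolate is O-silylated in situ, and both stereocentres of step 4 are erased.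

Step 6
Reactants: 11 silyl dienol ether
Product: 12 α-silyloxy ketone
Conditions: dimethyldioxirane, acetone/CH2Cl2, −78 → −20 °C
Reagents that add atoms: dimethyldioxirane, CC1(C)OO1
Why: Rubottom oxidation, in which the silyl enol ether (the more electron-rich alkene) is epoxidised on the face anti to the acetonide and a 1,4-silyl shift gives the α-silyloxy ketone, should set C7 with its oxygen trans to the C8 oxygen.

Step 7
Reactants: 12 α-silyloxy ketone
Product: 13 allylic alcohol
Conditions: SeO2 (0.5 equiv), t-BuOOH, CH2Cl2, 0 °C → rt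
Reagents that add atoms: tert-butyl hydroperoxide, CC(C)(C)OO
Why: SeO2 allylic oxidation (ene reaction, then [2,3]-sigmatropic shift) can only reach C5, because C7 has no hydrogen, and keeps the methylidene exocyclic; oxygen is expected on the face of C5 anti to the C7 silyloxy and C3a malonyl groups, which would set C5.

Step 8
Reactants: 13 allylic alcohol
Product: 14 C6-methyl alcohol
Conditions: H2 (1 atm), [Ir(cod)(PCy3)(py)]PF6 (10 mol %), CH2Cl2, rt
Reagents that add atoms: none
Why: hydroxyl-directed homogeneous hydrogenation, with iridium bound to C5–OH (and to the acetyl carbonyl on the same face), should deliver H2 to that face of the methylidene, so the new C6 methyl is trans to C5–OH and cis to the C7 oxygen.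

Step 9
Reactants: 14 C6-methyl alcohol
Product: 15 C5 tert-butyldiphenylsilyl ether
Conditions: TBDPSCl, imidazole, DMAP (cat.), DMF, 40 °C
Reagents that add atoms: tert-butylchlorodiphenylsilane, CC(C)(C)[Si](Cl)(c1ccccc1)c1ccccc1
Why: silylation of the only free hydroxyl gives an acid-stable ether that should last until the final step; no stereocentre changes.

Step 10
Reactants: 15 silyl ether; 16 acetaldehyde
Product: 17 aldol adduct
Conditions: LiN(SiMe3)2 (2.2 equiv), THF, −78 °C; CH3CHO; aq. NH4Cl
Reagents that add atoms: none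
Why: aldol addition of the methyl ketone enolate (the only enolisable ketone position, since C7 is quaternary; the malonate methine is deprotonated as a spectator) should give the β-hydroxy ketone as a carbinol mixture, which does not matter because that centre is removed in step 14.

Step 11
Reactants: 17 aldol adduct
Product: 18 β-acetoxy ketone
Conditions: Ac2O, pyridine, CH2Cl2, 0 °C → rt
Reagents that add atoms: acetic anhydride, CC(=O)OC(C)=O
Why: acetylation of the side-chain hydroxyl masks the butenoyl group as a β-acetoxy ketone until C8 is acylated, which avoids oxa-Michael closure of a free C8 hydroxyl onto an enone.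

Step 12
Reactants: 18 β-acetoxy ketone
Product: 19 triol
Conditions: TsOH·H2O (0.2 equiv), MeOH, rt
Reagents that add atoms: none
Why: acid-catalysed transketalisation should remove the acetonide and methanolysis the tertiary triethylsilyl ether, while the tert-butyl esters, the acetate and the TBDPS ether stay.

Step 13
Reactants: 19 triol
Product: 20 cis-fused lactone
Conditions: Tf2O (1.1 equiv), pyridine, CH2Cl2, −78 → 0 °C
Reagents that add atoms: none
Why: the less hindered secondary hydroxyl (C8a; C8–OH is flanked by quaternary C7) should be triflated and displaced with inversion by the carbonyl oxygen of a tert-butyl ester (neighbouring-group SN2 lactonisation with loss of isobutene), which closes the cis γ-lactone and sets C8a.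

Step 14
Reactants: 20 lactone; 21 (S)-2-methylbutanoic anhydride
Product: 23 C8 ester with (E)-butenoyl group, via acetoxy ketone ester 22 (not isolated)
Conditions: 21, DMAP, Et3N, CH2Cl2, rt; then DBU, 0 °C
Reagents that add atoms: none
Why: DMAP-catalysed acylation of the only secondary hydroxyl (the tertiary C7–OH should not react), then E1cB loss of acetic acid, should give the (E)-enone; the (S) centre of the ester comes from 21.

Step 15
Reactants: 23 butenoyl ester; 24 formaldehyde
Product: 26 C5-silylated target, via carboxy lactone 25 (not isolated)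
Conditions: TFA/CH2Cl2 (1:4), 0 °C → rt; evaporate; then 37% aq. CH2O, Et2NH, NaOAc/AcOH, rt → 50 °C
Reagents that add atoms: none
Why: acidolysis of the tert-butyl ester, then Mannich reaction of the α-carboxy lactone and decarboxylative loss of diethylamine (decarboxylative methylenation), should give the α-methylene lactone without touching a stereocentre.

Step 16
Reactants: 26 C5-silylated target
Product: 27 target (CNP0331957.1)
Conditions: HF·pyridine, THF, 0 °C → rt
Reagents that add atoms: none
Why: fluoride cleavage of the TBDPS ether should free C5–OH under conditions that the α-methylene lactone, the enone and the ester tolerate.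

## Compound list

1 | (3aS,6aS)-2,2-dimethyl-3a,6a-dihydro-4H-cyclopenta[d][1,3]dioxol-4-one | CC1(C)O[C@H]2C=CC(=O)[C@H]2O1 | starting material
2 | di-tert-butyl malonate | CC(C)(C)OC(=O)CC(=O)OC(C)(C)C | starting material
3 | di-tert-butyl 2-(2,2-dimethyl-6-oxotetrahydro-4H-cyclopenta[d][1,3]dioxol-4-yl)malonate; malonyl group trans to the two cis dioxolane oxygens | CC1(C)O[C@H]2[C@H](C(C(=O)OC(C)(C)C)C(=O)OC(C)(C)C)CC(=O)[C@H]2O1 | intermediate
4 | enol triflate of 3 (triflate on the former carbonyl carbon, double bond towards the malonyl-bearing carbon; configuration as in 3) | CC1(C)O[C@H]2[C@H](C(C(=O)OC(C)(C)C)C(=O)OC(C)(C)C)C=C(OS(=O)(=O)C(F)(F)F)[C@H]2O1 | intermediate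
5 | tributyl(1-ethoxyvinyl)stannane | CCCC[Sn](CCCC)(CCCC)C(=C)OCC | starting material
6 | ethoxydiene: 4 with 1-ethoxyvinyl in place of the triflate | CC1(C)O[C@H]2[C@H](C(C(=O)OC(C)(C)C)C(=O)OC(C)(C)C)C=C(C(=C)OCC)[C@H]2O1 | intermediate
7 | di-tert-butyl 2-(6-acetyl-2,2-dimethyl-3a,6a-dihydro-4H-cyclopenta[d][1,3]dioxol-4-yl)malonate; configuration as in 3 | CC1(C)O[C@H]2[C@H](C(C(=O)OC(C)(C)C)C(=O)OC(C)(C)C)C=C(C(C)=O)[C@H]2O1 | intermediate
8 | propa-1,2-diene (allene) | C=C=C | starting material
9 | cis-fused 1-acetyl-7-methylidenebicyclo[3.2.0]heptane with the acetonide and malonyl group of 7 (acetyl on the ring-fusion carbon C7, methylidene on C6); the isomer with the cyclobutane anti to the acetonide is drawn, and the syn isomer reacts alike | CC1(C)O[C@H]2[C@H](C(C(=O)OC(C)(C)C)C(=O)OC(C)(C)C)[C@@H]3CC(=C)[C@]3(C(C)=O)[C@H]2O1 | intermediate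
10 | samarium dienolate of the ring-expanded ketone (C6 methylidene, C7=C(CH3)O–SmI2) | CC1(C)O[C@H]2[C@H](C(C(=O)OC(C)(C)C)C(=O)OC(C)(C)C)CCC(=C)C(=C(C)O[Sm](I)I)[C@H]2O1 | intermediate
11 | cycloheptane with C8/C8a cis-acetonide, CH(CO2t-Bu)2 at C3a (trans to the acetonide), C6 methylidene and C7=C(CH3)OSiEt3 (enol ether geometry immaterial) | CC1(C)O[C@H]2[C@H](C(C(=O)OC(C)(C)C)C(=O)OC(C)(C)C)CCC(=C)C(=C(C)O[Si](CC)(CC)CC)[C@H]2O1 | intermediate
12 | 7-acetyl-7-(triethylsilyloxy) ketone: as 11, C7–OSiEt3 trans to the C8 oxygen | CC1(C)O[C@H]2[C@H](C(C(=O)OC(C)(C)C)C(=O)OC(C)(C)C)CCC(=C)[C@@](O[Si](CC)(CC)CC)(C(C)=O)[C@H]2O1 | intermediate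
13 | 12 with 5-OH (cis to the C8 oxygen, trans to C7–OSiEt3) | CC1(C)O[C@H]2[C@H](C(C(=O)OC(C)(C)C)C(=O)OC(C)(C)C)C[C@@H](O)C(=C)[C@@](O[Si](CC)(CC)CC)(C(C)=O)[C@H]2O1 | intermediate
14 | 13 with C6 methyl in place of the methylidene (methyl trans to 5-OH, cis to C7–OSiEt3) | CC1(C)O[C@H]2[C@H](C(C(=O)OC(C)(C)C)C(=O)OC(C)(C)C)C[C@@H](O)[C@H](C)[C@@](O[Si](CC)(CC)CC)(C(C)=O)[C@H]2O1 | intermediate
15 | 5-O-tert-butyldiphenylsilyl ether of 14 | CC1(C)O[C@H]2[C@H](C(C(=O)OC(C)(C)C)C(=O)OC(C)(C)C)C[C@@H](O[Si](c3ccccc3)(c3ccccc3)C(C)(C)C)[C@H](C)[C@@](O[Si](CC)(CC)CC)(C(C)=O)[C@H]2O1 | intermediate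
16 | acetaldehyde | CC=O | starting material
17 | 15 with 3-hydroxybutanoyl at C7 (carbinol epimers) | CC1(C)O[C@H]2[C@H](C(C(=O)OC(C)(C)C)C(=O)OC(C)(C)C)C[C@@H](O[Si](c3ccccc3)(c3ccccc3)C(C)(C)C)[C@H](C)[C@@](O[Si](CC)(CC)CC)(C(=O)CC(C)O)[C@H]2O1 | intermediate
18 | 15 with 3-acetoxybutanoyl at C7 | CC1(C)O[C@H]2[C@H](C(C(=O)OC(C)(C)C)C(=O)OC(C)(C)C)C[C@@H](O[Si](c3ccccc3)(c3ccccc3)C(C)(C)C)[C@H](C)[C@@](O[Si](CC)(CC)CC)(C(=O)CC(C)OC(C)=O)[C@H]2O1 | intermediate
19 | triol: C7–OH, C8–OH and C8a–OH free (C8/C8a cis, C7–OH trans to C8–OH), 5-OTBDPS, C6 methyl, 3-acetoxybutanoyl at C7, CH(CO2t-Bu)2 at C3a | O[C@H]1[C@H](C(C(=O)OC(C)(C)C)C(=O)OC(C)(C)C)C[C@@H](O[Si](c2ccccc2)(c2ccccc2)C(C)(C)C)[C@H](C)[C@@](O)(C(=O)CC(C)OC(C)=O)[C@H]1O | intermediate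
20 | tert-butyl (3aS,5R,6S,7S,8S,8aR)-7-(3-acetoxybutanoyl)-5-(tert-butyldiphenylsilyloxy)-7,8-dihydroxy-6-methyl-2-oxooctahydro-2H-cyclohepta[b]furan-3-carboxylate (C3 epimers) | CC(C)(C)OC(=O)C1C(=O)O[C@@H]2[C@H]1C[C@@H](O[Si](c3ccccc3)(c3ccccc3)C(C)(C)C)[C@H](C)[C@@](O)(C(=O)CC(C)OC(C)=O)[C@H]2O | intermediate
21 | (S)-2-methylbutanoic anhydride | CC[C@H](C)C(=O)OC(=O)[C@@H](C)CC | starting material
22 | 20 with C8–OH esterified by (2S)-2-methylbutanoyl | CC(C)(C)OC(=O)C1C(=O)O[C@@H]2[C@H]1C[C@@H](O[Si](c3ccccc3)(c3ccccc3)C(C)(C)C)[C@H](C)[C@@](O)(C(=O)CC(C)OC(C)=O)[C@H]2OC(=O)[C@@H](C)CC | intermediate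
23 | tert-butyl (3aS,5R,6S,7S,8S,8aR)-7-[(2E)-but-2-enoyl]-5-(tert-butyldiphenylsilyloxy)-7-hydroxy-6-methyl-8-{[(2S)-2-methylbutanoyl]oxy}-2-oxooctahydro-2H-cyclohepta[b]furan-3-carboxylate | CC(C)(C)OC(=O)C1C(=O)O[C@@H]2[C@H]1C[C@@H](O[Si](c3ccccc3)(c3ccccc3)C(C)(C)C)[C@H](C)[C@@](O)(C(=O)/C=C/C)[C@H]2OC(=O)[C@@H](C)CC | intermediate
24 | formaldehyde | C=O | starting material
25 | free C3 carboxylic acid of 23 | OC(=O)C1C(=O)O[C@@H]2[C@H]1C[C@@H](O[Si](c3ccccc3)(c3ccccc3)C(C)(C)C)[C@H](C)[C@@](O)(C(=O)/C=C/C)[C@H]2OC(=O)[C@@H](C)CC | intermediate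
26 | 5-O-tert-butyldiphenylsilyl ether of the target | C=C1C(=O)O[C@@H]2[C@H]1C[C@@H](O[Si](c3ccccc3)(c3ccccc3)C(C)(C)C)[C@H](C)[C@@](O)(C(=O)/C=C/C)[C@H]2OC(=O)[C@@H](C)CC | intermediate
27 | (3aS,5R,6S,7S,8S,8aR)-7-[(2E)-but-2-enoyl]-5,7-dihydroxy-6-methyl-3-methylidene-2-oxooctahydro-2H-cyclohepta[b]furan-8-yl (2S)-2-methylbutanoate | C=C1C(=O)O[C@@H]2[C@H]1C[C@@H](O)[C@H](C)[C@@](O)(C(=O)/C=C/C)[C@H]2OC(=O)[C@@H](C)CC | target

## Step count and risks

Total steps: 16. Longest linear sequence: 16 steps (1 → 27); compounds 2, 5, 8, 16, 21 and 24 are bought.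

Steps most likely to fail:

Step 5. Reduction or pinacol coupling of the ketyl may outrun C–C cleavage, and the dienolate may be protonated by the malonate methine, or lose the C8 oxygen by β-elimination, before it is silylated. The fallback sets out from 9 and uses a neutral radical chain. NaBH4 reduction of the ketone should give the carbinol F1, and 1,1′-thiocarbonyldiimidazole the O-(imidazol-1-ylthiocarbonyl) derivative F2. Bu3SnH/AIBN (toluene, 80 °C) should then generate the secondary carbinyl radical, which opens the cyclobutane by the same C4–C7 scission (Barton–McCombie-type radical fragmentation) to the ring-expanded 7-ethylidene-6-methylidene diene F3. OsO4/NMO dihydroxylation of the more substituted ethylidene alkene, anti to the acetonide, should give the diol F4, and Dess–Martin oxidation of its secondary alcohol the hydroxy ketone F5. Et3SiOTf/2,6-lutidine (−78 °C) should give 12, where the route is rejoined.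

Step 7. Oxygen delivery to C5 may show poor facial selectivity, and the alcohol may be over-oxidised to the enone. The fallback sets out from 12: if the oxidation gives mainly the C5-epimeric alcohol F6, Mitsunobu reaction (PPh3, DIAD, 4-nitrobenzoic acid) should invert it to the 4-nitrobenzoate F7, and K2CO3/MeOH should cleave the ester to give 13, where the route is rejoined.

Step 13. The two secondary hydroxyls may be poorly discriminated on triflation, and the triflate may eliminate or lactonise with retention instead of being displaced by the ester carbonyl. The fallback sets out from 19 and uses a carboxylate as the nucleophile. MsCl/2,4,6-collidine (−20 °C) should give the C8a mesylate F8, and TFA the malonic diacid mesylate F9. Cs2CO3 in DMF should close the cis lactone by carboxylate SN2 displacement, giving the carboxy lactone F10. Buffered CH2O/Et2NH decarboxylative methylenation should give the hydroxy α-methylene lactone F11, and acylation with 21/DMAP followed by DBU should give 26, where the route is rejoined.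

## Further compounds

F1 | step 5 | carbinol from reduction of the acetyl group of 9 (carbinol epimers) | CC1(C)O[C@H]2[C@H](C(C(=O)OC(C)(C)C)C(=O)OC(C)(C)C)[C@@H]3CC(=C)[C@]3(C(C)O)[C@H]2O1
F2 | step 5 | O-(imidazol-1-ylthiocarbonyl) derivative of F1 | CC1(C)O[C@H]2[C@H](C(C(=O)OC(C)(C)C)C(=O)OC(C)(C)C)[C@@H]3CC(=C)[C@]3(C(C)OC(=S)n4ccnc4)[C@H]2O1
F3 | step 5 | ring-expanded 7-ethylidene-6-methylidene diene | CC1(C)O[C@H]2[C@H](C(C(=O)OC(C)(C)C)C(=O)OC(C)(C)C)CCC(=C)C(=CC)[C@H]2O1
F4 | step 5 | diol: C7–OH (trans to the C8 oxygen) and 1-hydroxyethyl at C7 | CC1(C)O[C@H]2[C@H](C(C(=O)OC(C)(C)C)C(=O)OC(C)(C)C)CCC(=C)[C@@](O)(C(C)O)[C@H]2O1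
F5 | step 5 | 7-acetyl-7-hydroxy ketone (desilyl 12) | CC1(C)O[C@H]2[C@H](C(C(=O)OC(C)(C)C)C(=O)OC(C)(C)C)CCC(=C)[C@@](O)(C(C)=O)[C@H]2O1
F6 | step 7 | C5 epimer of 13 | CC1(C)O[C@H]2[C@H](C(C(=O)OC(C)(C)C)C(=O)OC(C)(C)C)C[C@H](O)C(=C)[C@@](O[Si](CC)(CC)CC)(C(C)=O)[C@H]2O1
F7 | step 7 | 4-nitrobenzoate of 13 | CC1(C)O[C@H]2[C@H](C(C(=O)OC(C)(C)C)C(=O)OC(C)(C)C)C[C@@H](OC(=O)c3ccc(cc3)[N+](=O)[O-])C(=C)[C@@](O[Si](CC)(CC)CC)(C(C)=O)[C@H]2O1
F8 | step 13 | C8a methanesulfonate of 19 | CS(=O)(=O)O[C@H]1[C@H](C(C(=O)OC(C)(C)C)C(=O)OC(C)(C)C)C[C@@H](O[Si](c2ccccc2)(c2ccccc2)C(C)(C)C)[C@H](C)[C@@](O)(C(=O)CC(C)OC(C)=O)[C@H]1O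
F9 | step 13 | malonic diacid of F8 | CS(=O)(=O)O[C@H]1[C@H](C(C(=O)O)C(=O)O)C[C@@H](O[Si](c2ccccc2)(c2ccccc2)C(C)(C)C)[C@H](C)[C@@](O)(C(=O)CC(C)OC(C)=O)[C@H]1O
F10 | step 13 | cis-fused α-carboxy lactone with free C8–OH | OC(=O)C1C(=O)O[C@@H]2[C@H]1C[C@@H](O[Si](c3ccccc3)(c3ccccc3)C(C)(C)C)[C@H](C)[C@@](O)(C(=O)CC(C)OC(C)=O)[C@H]2O
F11 | step 13 | α-methylene lactone with free C8–OH and 3-acetoxybutanoyl group | C=C1C(=O)O[C@@H]2[C@H]1C[C@@H](O[Si](c3ccccc3)(c3ccccc3)C(C)(C)C)[C@H](C)[C@@](O)(C(=O)CC(C)OC(C)=O)[C@H]2O
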